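## Retrosynthetic overview

1. The sulfate goes onto the phenol oxygen next to the benzylic carbon late; that oxygen is unmasked from an allyl ether, and the benzyl ether (other catechol oxygen) and silyl ether (CH2OH) come off after sulfation.
2. The aryl–CH2 bond is cut next: an arylcopper made from a protected 3-bromo-4,5-dihydroxybenzaldehyde attacks a primary allylic bromide in an SN2 reaction.
3. The allylic bromide comes from a tetrasubstituted enol triflate (carbonylation, reduction, bromination), and the triflate from a cis-fused 5,5,8a-trimethyldecalin-1-one (α-methylation, triflation).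
4. The cis-decalone comes from (S)-Wieland–Miescher ketone: ketoreductase reduction of the saturated carbonyl, cis-selective hydrogenation, C-4 gem-dimethylation, Wolff–Kishner reduction, re-oxidation.
5. Ring order: ring B is the ring of 2-methylcyclohexane-1,3-dione, ring A is annulated onto it (proline-catalysed Robinson annulation, first stereocentre), and the arene is bought.

## Notes before the steps

- Stereochemical reading of the target: a cis-fused decalin, (4aR,8aS) in naphthalene locants, with the ring-fusion H and the angular CH3 on the same face.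
- Locants such as C-3, C-4, C-5, C-8, C-9, C-10, C-11 in the comments are drimane locants (C-10 angular-methyl carbon, C-5 ring-fusion CH, C-4 gem-dimethyl carbon, C-8/C-9 olefin carbons, C-11 benzylic CH2). Names use naphthalene locants. "Dec" = (4aR,8aS)-2,5,5,8a-tetramethyl-3,4,4a,5,6,7,8,8a-octahydronaphthalen-1-yl.
- Assumption: aryl sulfate monoesters are drawn as the free acids, as in the given SMILES; in the flask they are handled as their salts.

## Route

Step 1
Reactants: 1 2-methylcyclohexane-1,3-dione; 2 but-3-en-2-one (methyl vinyl ketone)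
Product: 3 2-methyl-2-(3-oxobutyl)cyclohexane-1,3-dione
Conditions: Et3N (1 mol%), neat, 25 °C
Reagents that add atoms: none
Why: Base-catalysed Michael addition of the acidic dione C–H to the enone; the triketone is achiral, so no stereocentre arises.

Step 2
Reactants: 3 2-methyl-2-(3-oxobutyl)cyclohexane-1,3-dione
Product: 5 (S)-8a-methyl-3,4,8,8a-tetrahydronaphthalene-1,6(2H,7H)-dione [(S)-Wieland–Miescher ketone], via cis-fused ketol 4 (not isolated)
Conditions: L-proline (5 mol%), DMSO, 25 °C; one recrystallisation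
Reagents that add atoms: none
Why: Proline-catalysed intramolecular aldol condensation (Hajos–Parrish–Eder–Sauer–Wiechert reaction), in which the L-proline enamine attacks one of the two enantiotopic ring carbonyls and so fixes the quaternary carbon as S (about 70% ee, raised by recrystallisation and by step 3).

Step 3
Reactants: 5 (S)-Wieland–Miescher ketone
Product: 6 (4aS,5S)-5-hydroxy-4a-methyl-4,4a,5,6,7,8-hexahydronaphthalen-2(3H)-one
Conditions: ketoreductase (NADPH-dependent alcohol dehydrogenase), NADP+ (cat.), i-PrOH (10 vol%), KH2PO4/K2HPO4 buffer pH 7, 30 °C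
Reagents that add atoms: none
Why: Enzymatic carbonyl reduction by a ketoreductase, which reduces only the saturated ketone of the S enantiomer from one face (OH cis to the angular methyl) and leaves the enone; residual (R)-5 is not converted to 6 and is removed, so 6 is enantiopure.

Step 4
Reactants: 6 (4aS,5S)-5-hydroxy-4a-methyl-4,4a,5,6,7,8-hexahydronaphthalen-2(3H)-one
Product: 7 (4aS,5S,8aR)-5-hydroxy-4a-methyloctahydronaphthalen-2(1H)-one (cis-fused)
Conditions: H2 (1 atm), 10% Pd/C, pyridine, 25 °C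
Reagents that add atoms: none
Why: Heterogeneous hydrogenation of an angular-methyl octalenone in basic medium adds hydrogen to C-5 from the face of the angular methyl (as Δ4-3-keto steroids give 5β products), helped by the hydroxyl on that face, which sets the cis ring fusion; the minor trans isomer is removed by chromatography.

Step 5
Reactants: 7 (4aS,5S,8aR)-5-hydroxy-4a-methyloctahydronaphthalen-2(1H)-one
Product: 8 (4aS,5S,8aR)-5-(methoxymethoxy)-4a-methyloctahydronaphthalen-2(1H)-one
Conditions: MOMCl, i-Pr2NEt, CH2Cl2, 0 → 40 °C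
Reagents that add atoms: chloromethyl methyl ether COCCl
Why: O-Alkylation to a methoxymethyl acetal, which is inert to the strong bases of the next two steps.

Step 6
Reactants: 8 (4aS,5S,8aR)-5-(methoxymethoxy)-4a-methyloctahydronaphthalen-2(1H)-one
Product: 10 (4aS,5S,8aS)-5-(methoxymethoxy)-1,1,4a-trimethyloctahydronaphthalen-2(1H)-one, via monomethyl ketone 9 (not isolated)
Conditions: KOt-Bu (2.3 equiv), MeI (3 equiv), t-BuOH–THF, 0 → 25 °C
Reagents that add atoms: iodomethane CI
Why: Thermodynamic enolate alkylation: cis-fused 3-decalones enolise toward the ring-fusion side (C-4), as 5β-3-keto steroids do, so both methyl groups enter at C-4; no stereocentre is enolisable (the 8a descriptor changes from R to S only because of CIP priorities).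

Step 7
Reactants: 10 (4aS,5S,8aS)-5-(methoxymethoxy)-1,1,4a-trimethyloctahydronaphthalen-2(1H)-one
Product: 12 (1S,4aR,8aS)-1-(methoxymethoxy)-5,5,8a-trimethyldecahydronaphthalene, via hydrazone 11 (not isolated)
Conditions: N2H4·H2O, KOH, diethylene glycol, 140 → 210 °C
Reagents that add atoms: hydrazine hydrate NN.O (its nitrogens sit in 11 only)
Why: Wolff–Kishner reduction (Huang-Minlon conditions) removes the C-3 carbonyl; the acetal is stable to hot alkali.

Step 8
Reactants: 12 (1S,4aR,8aS)-1-(methoxymethoxy)-5,5,8a-trimethyldecahydronaphthalene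
Product: 13 (1S,4aR,8aS)-5,5,8a-trimethyldecahydronaphthalen-1-ol
Conditions: HCl (cat.), MeOH, 50 °C
Reagents that add atoms: none
Why: Acid-catalysed transacetalisation cleaves the methoxymethyl ether; nothing else in 12 is acid-sensitive.

Step 9
Reactants: 13 (1S,4aR,8aS)-5,5,8a-trimethyldecahydronaphthalen-1-ol
Product: 14 (4aR,8aS)-5,5,8a-trimethyloctahydronaphthalen-1(2H)-one (cis-fused)
Conditions: Dess–Martin periodinane, NaHCO3, CH2Cl2, 25 °C
Reagents that add atoms: none
Why: Dess–Martin oxidation of the hindered secondary alcohol under neutral conditions; the carbinol stereocentre is deliberately erased.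

Step 10
Reactants: 14 (4aR,8aS)-5,5,8a-trimethyloctahydronaphthalen-1(2H)-one
Product: 16 (4aR,8aS)-2,5,5,8a-tetramethyloctahydronaphthalen-1(2H)-one (C-2 epimers), via lithium enolate 15 (not isolated)
Conditions: LiN(i-Pr)2, THF, −78 °C; MeI, −78 → 0 °C
Reagents that add atoms: iodomethane CI; lithium diisopropylamide [Li+].CC(C)[N-]C(C)C (lithium in 15 only)
Why: Kinetic enolate alkylation, regiospecific because C-8 is the only enolisable position (C-10 is quaternary); the new centre is uncontrolled and is destroyed in step 11.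

Step 11
Reactants: 16 (4aR,8aS)-2,5,5,8a-tetramethyloctahydronaphthalen-1(2H)-one
Product: 18 (4aR,8aS)-2,5,5,8a-tetramethyl-3,4,4a,5,6,7,8,8a-octahydronaphthalen-1-yl trifluoromethanesulfonate, via potassium enolate 17 (not isolated)
Conditions: KN(SiMe3)2, THF, −78 → 0 °C; PhNTf2, 0 → 25 °C
Reagents that add atoms: N-phenylbis(trifluoromethanesulfonimide) O=S(=O)(N(c1ccccc1)S(=O)(=O)C(F)(F)F)C(F)(F)F; potassium hexamethyldisilazide [K+].C[Si](C)(C)[N-][Si](C)(C)C (potassium in 17 only)
Why: Enolate O-triflation: the only possible enolate is the tetrasubstituted one, and trapping it fixes the C-8/C-9 olefin of the target (the same substitution pattern as the known triflate of 2,2,6-trimethylcyclohexanone).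

Step 12
Reactants: 18 enol triflate
Product: 19 methyl (4aR,8aS)-2,5,5,8a-tetramethyl-3,4,4a,5,6,7,8,8a-octahydronaphthalene-1-carboxylate
Conditions: Pd(OAc)2 (5 mol%), Ph2P(CH2)3PPh2 (10 mol%), CO (1 atm), MeOH, Et3N, DMF, 70 °C
Reagents that add atoms: carbon monoxide [C-]#[O+]; methanol CO
Why: Palladium-catalysed methoxycarbonylation of an alkenyl triflate (oxidative addition, CO insertion, methanolysis) installs C-11 without moving the olefin.

Step 13
Reactants: 19 methyl ester
Product: 21 [(4aR,8aS)-2,5,5,8a-tetramethyl-3,4,4a,5,6,7,8,8a-octahydronaphthalen-1-yl]methanol, via enal 20 (not isolated)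
Conditions: i-Bu2AlH (2.5 equiv), CH2Cl2, −78 → 0 °C; aq. potassium sodium tartrate
Reagents that add atoms: none
Why: 1,2-Selective hydride reduction of the conjugated ester to the allylic alcohol.

Step 14
Reactants: 21 allylic alcohol
Product: 22 (4aR,8aS)-1-(bromomethyl)-2,5,5,8a-tetramethyl-3,4,4a,5,6,7,8,8a-octahydronaphthalene
Conditions: PBr3 (0.4 equiv), pyridine (cat.), Et2O, −10 → 0 °C; used crude
Reagents that add atoms: phosphorus tribromide BrP(Br)Br
Why: SN2 bromination of the primary allylic alcohol through its phosphite ester; the primary bromide with the tetrasubstituted olefin is the favoured allylic isomer.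

Step 15
Reactants: 23 3-bromo-4,5-dihydroxybenzaldehyde
Product: 24 3-bromo-5-hydroxy-4-(prop-2-en-1-yloxy)benzaldehyde
Conditions: allyl bromide (1.05 equiv), Li2CO3, DMF, 45 °C
Reagents that add atoms: allyl bromide C=CCBr
Why: Regioselective Williamson etherification: the weak base ionises only the more acidic 4-OH (para to the formyl group), so the oxygen destined for the sulfate gets the allyl group.

Step 16
Reactants: 24 3-bromo-5-hydroxy-4-(prop-2-en-1-yloxy)benzaldehyde
Product: 25 3-(benzyloxy)-5-bromo-4-(prop-2-en-1-yloxy)benzaldehyde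
Conditions: BnBr, K2CO3, DMF, 25 °C
Reagents that add atoms: benzyl bromide BrCc1ccccc1
Why: Williamson etherification of the remaining phenol with a group that cannot migrate to the neighbouring oxygen later.

Step 17
Reactants: 25 3-(benzyloxy)-5-bromo-4-(prop-2-en-1-yloxy)benzaldehyde
Product: 26 [3-(benzyloxy)-5-bromo-4-(prop-2-en-1-yloxy)phenyl]methanol
Conditions: NaBH4, MeOH, 0 °C
Reagents that add atoms: none
Why: Borohydride reduction of the aldehyde; aryl bromide and ethers are untouched.

Step 18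
Reactants: 26 [3-(benzyloxy)-5-bromo-4-(prop-2-en-1-yloxy)phenyl]methanol
Product: 27 {[3-(benzyloxy)-5-bromo-4-(prop-2-en-1-yloxy)phenyl]methoxy}(tert-butyl)dimethylsilane
Conditions: TBSCl, imidazole, DMF, 25 °C
Reagents that add atoms: tert-butyldimethylsilyl chloride CC(C)(C)[Si](C)(C)Cl
Why: Silylation of the primary alcohol gives an ether stable to organolithium and copper reagents and removable by fluoride at the end.

Step 19
Reactants: 27 aryl bromide (1.3 equiv); 22 allylic bromide
Product: 30 {[3-(benzyloxy)-4-(prop-2-en-1-yloxy)-5-(Dec-methyl)phenyl]methoxy}(tert-butyl)dimethylsilane, via aryllithium 28 (not isolated), via arylcopper 29 (not isolated)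
Conditions: n-BuLi, THF, −78 °C; CuBr·SMe2, −78 → −40 °C; then 22, −40 → 0 °C
Reagents that add atoms: n-butyllithium [Li]CCCC (lithium in 28 only); CuBr·SMe2 CSC.[Cu]Br (copper in 29 only)
Why: Bromine–lithium exchange, transmetalation and copper-mediated allylic substitution (as in arene prenylations); attack is at the primary carbon because the γ-carbon C-8 is fully substituted, so the olefin stays and no stereocentre is touched.

Step 20
Reactants: 30 coupled allyl ether
Product: 31 2-(benzyloxy)-4-{[(tert-butyldimethylsilyl)oxy]methyl}-6-(Dec-methyl)phenol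
Conditions: Pd(PPh3)4 (5 mol%), morpholine, THF, 25 °C
Reagents that add atoms: none
Why: Tsuji–Trost deallylation: zerovalent palladium ionises the aryl allyl ether and morpholine traps the allyl fragment, freeing only this phenol without acid (acid could close a chroman onto the olefin).

Step 21
Reactants: 31 phenol
Product: 32 2-(benzyloxy)-4-{[(tert-butyldimethylsilyl)oxy]methyl}-6-(Dec-methyl)phenyl hydrogen sulfate
Conditions: SO3·pyridine (5 equiv), pyridine, 50 °C; aq. NaHCO3 work-up
Reagents that add atoms: sulfur trioxide–pyridine complex [O-]S(=O)(=O)[n+]1ccccc1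
Why: O-Sulfation (sulfuryl transfer) of the only free hydroxyl; the benzyl group on the neighbouring oxygen cannot migrate, so the position of the sulfate is secured.

Step 22
Reactants: 32 benzyl-protected sulfate
Product: 33 4-{[(tert-butyldimethylsilyl)oxy]methyl}-2-hydroxy-6-(Dec-methyl)phenyl hydrogen sulfate
Conditions: H2 (1 atm), 10% Pd/C, EtOAc, 25 °C
Reagents that add atoms: none
Why: Catalytic hydrogenolysis of the aryl benzyl ether; the hindered tetrasubstituted olefin, the aryl sulfate and the silyl ether are inert under these conditions.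

Step 23
Reactants: 33 silyl-protected sulfate
Product: 34 2-hydroxy-4-(hydroxymethyl)-6-(Dec-methyl)phenyl hydrogen sulfate (target, CNP0263972.2)
Conditions: Bu4NF, THF, 0 → 25 °C
Reagents that add atoms: none
Why: Fluoride-mediated desilylation; aryl sulfate monoesters tolerate fluoride and base, so the target is released without acid.

## Compound list

1 | 2-methylcyclohexane-1,3-dione | CC1C(=O)CCCC1=O | starting material
2 | but-3-en-2-one (methyl vinyl ketone) | CC(=O)C=C | starting material
3 | 2-methyl-2-(3-oxobutyl)cyclohexane-1,3-dione | CC(=O)CCC1(C)C(=O)CCCC1=O | intermediate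
4 | (4aS,8aS)-4a-hydroxy-8a-methyloctahydronaphthalene-1,6-dione, cis-fused ketol (not isolated) | C1C(=O)[C@@]2(C)CCC(=O)C[C@@]2(O)CC1 | intermediate
5 | (S)-8a-methyl-3,4,8,8a-tetrahydronaphthalene-1,6(2H,7H)-dione | C1C(=O)[C@@]2(C)CCC(=O)C=C2CC1 | intermediate
6 | (4aS,5S)-5-hydroxy-4a-methyl-4,4a,5,6,7,8-hexahydronaphthalen-2(3H)-one | C1[C@H](O)[C@@]2(C)CCC(=O)C=C2CC1 | intermediate
7 | (4aS,5S,8aR)-5-hydroxy-4a-methyloctahydronaphthalen-2(1H)-one, cis-fused | C1[C@H](O)[C@@]2(C)CCC(=O)C[C@H]2CC1 | intermediate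
8 | (4aS,5S,8aR)-5-(methoxymethoxy)-4a-methyloctahydronaphthalen-2(1H)-one | C1[C@H](OCOC)[C@@]2(C)CCC(=O)C[C@H]2CC1 | intermediate
9 | (4aS,5S,8aR)-5-(methoxymethoxy)-1,4a-dimethyloctahydronaphthalen-2(1H)-one, C-1 epimers (not isolated) | C1[C@H](OCOC)[C@@]2(C)CCC(=O)C(C)[C@H]2CC1 | intermediate
10 | (4aS,5S,8aS)-5-(methoxymethoxy)-1,1,4a-trimethyloctahydronaphthalen-2(1H)-one | C1[C@H](OCOC)[C@@]2(C)CCC(=O)C(C)(C)[C@H]2CC1 | intermediate
11 | hydrazone of 10 (not isolated) | C1[C@H](OCOC)[C@@]2(C)CCC(=NN)C(C)(C)[C@H]2CC1 | intermediate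
12 | (1S,4aR,8aS)-1-(methoxymethoxy)-5,5,8a-trimethyldecahydronaphthalene | C1[C@H](OCOC)[C@@]2(C)CCCC(C)(C)[C@H]2CC1 | intermediate
13 | (1S,4aR,8aS)-5,5,8a-trimethyldecahydronaphthalen-1-ol | C1[C@H](O)[C@@]2(C)CCCC(C)(C)[C@H]2CC1 | intermediate
14 | (4aR,8aS)-5,5,8a-trimethyloctahydronaphthalen-1(2H)-one | C1C(=O)[C@@]2(C)CCCC(C)(C)[C@H]2CC1 | intermediate
15 | lithium enolate of 14 (not isolated) | C1=C([O-])[C@@]2(C)CCCC(C)(C)[C@H]2CC1.[Li+] | intermediate
16 | (4aR,8aS)-2,5,5,8a-tetramethyloctahydronaphthalen-1(2H)-one, C-2 epimers | CC1C(=O)[C@@]2(C)CCCC(C)(C)[C@H]2CC1 | intermediate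
17 | potassium enolate of 16 (not isolated) | CC1=C([O-])[C@@]2(C)CCCC(C)(C)[C@H]2CC1.[K+] | intermediate
18 | Dec trifluoromethanesulfonate | CC1=C(OS(=O)(=O)C(F)(F)F)[C@@]2(C)CCCC(C)(C)[C@H]2CC1 | intermediate
19 | methyl Dec-carboxylate | CC1=C(C(=O)OC)[C@@]2(C)CCCC(C)(C)[C@H]2CC1 | intermediate
20 | Dec-carbaldehyde (not isolated) | CC1=C(C=O)[C@@]2(C)CCCC(C)(C)[C@H]2CC1 | intermediate
21 | Dec-methanol | CC1=C(CO)[C@@]2(C)CCCC(C)(C)[C@H]2CC1 | intermediate
22 | Dec-methyl bromide | CC1=C(CBr)[C@@]2(C)CCCC(C)(C)[C@H]2CC1 | intermediate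
23 | 3-bromo-4,5-dihydroxybenzaldehyde | O=Cc1cc(O)c(O)c(Br)c1 | starting material
24 | 3-bromo-5-hydroxy-4-(prop-2-en-1-yloxy)benzaldehyde | O=Cc1cc(O)c(OCC=C)c(Br)c1 | intermediate
25 | 3-(benzyloxy)-5-bromo-4-(prop-2-en-1-yloxy)benzaldehyde | O=Cc1cc(OCc2ccccc2)c(OCC=C)c(Br)c1 | intermediate
26 | [3-(benzyloxy)-5-bromo-4-(prop-2-en-1-yloxy)phenyl]methanol | OCc1cc(OCc2ccccc2)c(OCC=C)c(Br)c1 | intermediate
27 | {[3-(benzyloxy)-5-bromo-4-(prop-2-en-1-yloxy)phenyl]methoxy}(tert-butyl)dimethylsilane | CC(C)(C)[Si](C)(C)OCc1cc(OCc2ccccc2)c(OCC=C)c(Br)c1 | intermediate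
28 | aryllithium from 27 (not isolated) | CC(C)(C)[Si](C)(C)OCc1cc(OCc2ccccc2)c(OCC=C)c([Li])c1 | intermediate
29 | arylcopper from 28 (not isolated) | CC(C)(C)[Si](C)(C)OCc1cc(OCc2ccccc2)c(OCC=C)c([Cu])c1 | intermediate
30 | {[3-(benzyloxy)-4-(prop-2-en-1-yloxy)-5-(Dec-methyl)phenyl]methoxy}(tert-butyl)dimethylsilane | CC1=C(Cc2cc(CO[Si](C)(C)C(C)(C)C)cc(OCc3ccccc3)c2OCC=C)[C@@]2(C)CCCC(C)(C)[C@H]2CC1 | intermediate
31 | 2-(benzyloxy)-4-{[(tert-butyldimethylsilyl)oxy]methyl}-6-(Dec-methyl)phenol | CC1=C(Cc2cc(CO[Si](C)(C)C(C)(C)C)cc(OCc3ccccc3)c2O)[C@@]2(C)CCCC(C)(C)[C@H]2CC1 | intermediate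
32 | 2-(benzyloxy)-4-{[(tert-butyldimethylsilyl)oxy]methyl}-6-(Dec-methyl)phenyl hydrogen sulfate | CC1=C(Cc2cc(CO[Si](C)(C)C(C)(C)C)cc(OCc3ccccc3)c2OS(=O)(=O)O)[C@@]2(C)CCCC(C)(C)[C@H]2CC1 | intermediate
33 | 4-{[(tert-butyldimethylsilyl)oxy]methyl}-2-hydroxy-6-(Dec-methyl)phenyl hydrogen sulfate | CC1=C(Cc2cc(CO[Si](C)(C)C(C)(C)C)cc(O)c2OS(=O)(=O)O)[C@@]2(C)CCCC(C)(C)[C@H]2CC1 | intermediate
34 | 2-hydroxy-4-(hydroxymethyl)-6-{[(4aR,8aS)-2,5,5,8a-tetramethyl-3,4,4a,5,6,7,8,8a-octahydronaphthalen-1-yl]methyl}phenyl hydrogen sulfate | CC1=C(Cc2cc(CO)cc(O)c2OS(=O)(=O)O)[C@@]2(C)CCCC(C)(C)[C@H]2CC1 | target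

## Step count and risks

Total step count: 23. Longest linear sequence: 19 (steps 1–14, then 19–23); steps 15–18 build the aryl fragment.

The three steps most likely to fail:

Step 6 (C-4 gem-dimethylation of cis-ketone 8). The risk is methylation at C-2 or over-methylation. The fallback sets out from hydroxy enone 6 and comes back at alcohol 13; it installs the gem-dimethyl group before the ring fusion is set and so also replaces step 4. Compound 6 is protected (MOMCl, i-Pr2NEt) as (4aS,5S)-5-(methoxymethoxy)-4a-methyl-4,4a,5,6,7,8-hexahydronaphthalen-2(3H)-one F1. Deconjugative α,α-dimethylation through the extended dienolate (KOt-Bu, MeI, t-BuOH) gives (4aS,5S)-5-(methoxymethoxy)-1,1,4a-trimethyl-3,4,4a,5,6,7-hexahydronaphthalen-2(1H)-one F2. Wolff–Kishner reduction through its hydrazone F3 gives (1S,8aS)-1-(methoxymethoxy)-5,5,8a-trimethyl-1,2,3,5,6,7,8,8a-octahydronaphthalene F4, and HCl in MeOH frees (1S,8aS)-5,5,8a-trimethyl-1,2,3,5,6,7,8,8a-octahydronaphthalen-1-ol F5. Hydroxyl-directed hydrogenation with [Ir(cod)(PCy3)(py)]PF6 (H2, CH2Cl2) then delivers hydrogen to C-5 from the face of the homoallylic hydroxyl, which is the face of the angular methyl, and gives 13.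

Step 19 (fragment union). The risks are elimination of the hindered allylic bromide and side reactions of the ortho-allyloxy aryllithium. The fallback sets out from allylic alcohol 21 and aryl bromide 27 and comes back at 30; it forms the same bond by carbonyl addition and deoxygenation. MnO2 in CH2Cl2 oxidises 21 to enal 20, this time isolated. Aryllithium 28 (from 27 and n-BuLi, THF, −78 °C) adds 1,2 to give [3-(benzyloxy)-4-(prop-2-en-1-yloxy)-5-{[(tert-butyldimethylsilyl)oxy]methyl}phenyl](Dec)methanol F6 as both carbinol epimers. Ionic hydrogenation (Et3SiH, CF3CO2H, CH2Cl2, −78 °C) removes the hydroxyl; hydride enters at the benzylic end of the allyl–benzyl cation, so the tetrasubstituted olefin is kept, and 30 results.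

Step 21 (sulfation of a phenol flanked by two ortho substituents). The risk is sluggish or incomplete sulfation and difficult purification of the salt. The fallback sets out from phenol 31 and comes back at 32; it uses a protected sulfate diester. Phenol 31 reacts with 2,2,2-trichloroethyl chlorosulfate (Et3N, DMAP, THF) to give the neutral, chromatographable 2-(benzyloxy)-4-{[(tert-butyldimethylsilyl)oxy]methyl}-6-(Dec-methyl)phenyl 2,2,2-trichloroethyl sulfate F7. Zinc dust and HCO2NH4 in MeOH remove the trichloroethyl group by reductive fragmentation and give 32.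

## Further compounds

F1 | step 6 | (4aS,5S)-5-(methoxymethoxy)-4a-methyl-4,4a,5,6,7,8-hexahydronaphthalen-2(3H)-one | C1[C@H](OCOC)[C@@]2(C)CCC(=O)C=C2CC1
F2 | step 6 | (4aS,5S)-5-(methoxymethoxy)-1,1,4a-trimethyl-3,4,4a,5,6,7-hexahydronaphthalen-2(1H)-one | C1[C@H](OCOC)[C@@]2(C)CCC(=O)C(C)(C)C2=CC1
F3 | step 6 | hydrazone of F2 | C1[C@H](OCOC)[C@@]2(C)CCC(=NN)C(C)(C)C2=CC1
F4 | step 6 | (1S,8aS)-1-(methoxymethoxy)-5,5,8a-trimethyl-1,2,3,5,6,7,8,8a-octahydronaphthalene | C1[C@H](OCOC)[C@@]2(C)CCCC(C)(C)C2=CC1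
F5 | step 6 | (1S,8aS)-5,5,8a-trimethyl-1,2,3,5,6,7,8,8a-octahydronaphthalen-1-ol | C1[C@H](O)[C@@]2(C)CCCC(C)(C)C2=CC1
F6 | step 19 | [3-(benzyloxy)-4-(prop-2-en-1-yloxy)-5-{[(tert-butyldimethylsilyl)oxy]methyl}phenyl](Dec)methanol, both carbinol epimers | CC1=C(C(O)c2cc(CO[Si](C)(C)C(C)(C)C)cc(OCc3ccccc3)c2OCC=C)[C@@]2(C)CCCC(C)(C)[C@H]2CC1
F7 | step 21 | 2-(benzyloxy)-4-{[(tert-butyldimethylsilyl)oxy]methyl}-6-(Dec-methyl)phenyl 2,2,2-trichloroethyl sulfate | CC1=C(Cc2cc(CO[Si](C)(C)C(C)(C)C)cc(OCc3ccccc3)c2OS(=O)(=O)OCC(Cl)(Cl)Cl)[C@@]2(C)CCCC(C)(C)[C@H]2CC1
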